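## Retrosynthetic overview

1. Target 22 ⇐ hydrogenolysis of three benzyl ethers in 21; the C2 carbinol ⇐ oxazaborolidine-controlled reduction of the α,α-diaryl ketone 20.
2. Key C1–C2 bond ⇐ carbene-generated acyl anion equivalent of arylacetaldehyde 18 adding 1,4 to the ring A ortho-quinone methide 19. Both carbons are electrophilic in their normal polarity; this step sets C1.
3. Quinone methide precursor, sulfone 16 ⇐ salicylaldehyde 11 + aryllithium 14 (ring D), then sulfinate trapping.
4. 11 ⇐ ortho-formylation of (R)-isomucronulatol 10 ⇐ asymmetric hydrogenation of isoflavene 8 (sets C3).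
5. Ring order: rings A, B, D and E are bought as arenes; the only ring formed is the pyran ring C, by O-alkylation and intramolecular Wittig reaction of phosphonium salt 6 with bromoketone 3.

Assumption: compounds 1, 4, 12 and 17 are taken as catalogue chemicals; the named enantiomer of the Ir ligand is that assumed to give the stated configuration, and its mirror image is used if the first run shows the opposite sense; the enantiomer of the triazolium salt that furnishes 20, as judged from the first run, is the one used.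

Descriptor note: in 20 and 21 the C1 descriptor is S, in the target it is R; the geometry is the same, because the benzyloxy-substituted ring D outranks ring A by the CIP rules until the benzyl groups are removed.

Abbreviations: cod = cycloocta-1,5-diene; tBu-PHOX = (S)-4-tert-butyl-2-[2-(diphenylphosphanyl)phenyl]-4,5-dihydrooxazole; BArF = tetrakis[3,5-bis(trifluoromethyl)phenyl]borate; Me-CBS = 1-methyl-3,3-diphenyltetrahydro-1H,3H-pyrrolo[1,2-c][1,3,2]oxazaborole; DMP = 1,1,1-triacetoxy-1,1-dihydro-1,2-benziodoxol-3(1H)-one.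

## Route

Step 1
Reactants: 1 1-(2-hydroxy-3,4-dimethoxyphenyl)ethan-1-one
Product: 2 1-[2-(benzyloxy)-3,4-dimethoxyphenyl]ethan-1-one
Conditions: BnBr, K2CO3, DMF, 60 °C
Reagents that add atoms: benzyl bromide, BrCc1ccccc1
Why: Williamson ether synthesis; the benzyl group blocks benzofuranone formation in step 4 and is removed later by H2.

Step 2
Reactants: 2 1-[2-(benzyloxy)-3,4-dimethoxyphenyl]ethan-1-one
Product: 3 1-[2-(benzyloxy)-3,4-dimethoxyphenyl]-2-bromoethan-1-one
Conditions: CuBr2 (2.1 equiv), EtOAc/CHCl3, reflux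
Reagents that add atoms: CuBr2, Br[Cu]Br
Why: King–Ostrum α-bromination, in which CuBr2 brominates the enol of the aryl methyl ketone at the methyl group without touching the ring.

Step 3
Reactants: 4 4-(benzyloxy)-2-hydroxybenzaldehyde
Product: 6 [4-(benzyloxy)-2-hydroxybenzyl]triphenylphosphonium bromide, via benzylic alcohol 5 (not isolated)
Conditions: NaBH4, MeOH, 0 °C; extractive work-up, solvent swap; then PPh3·HBr, MeCN, 80 °C
Reagents that add atoms: triphenylphosphine hydrobromide, Br.c1ccc(cc1)P(c1ccccc1)c1ccccc1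
Why: hydride reduction of the aldehyde, then SN1 phosphonium salt formation, because the electron-rich ortho-hydroxybenzyl alcohol ionises under HBr and the cation is captured by PPh3.

Step 4
Reactants: 6 [4-(benzyloxy)-2-hydroxybenzyl]triphenylphosphonium bromide; 3 1-[2-(benzyloxy)-3,4-dimethoxyphenyl]-2-bromoethan-1-one
Product: 8 7-(benzyloxy)-3-[2-(benzyloxy)-3,4-dimethoxyphenyl]-2H-chromene, via keto phosphonium salt 7 (not isolated)
Conditions: K2CO3 (1.1 equiv), MeCN, rt; then KOtBu (1.2 equiv), 60 °C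
Reagents that add atoms: none
Why: Williamson O-alkylation of the phenoxide by the α-bromoketone, then intramolecular Wittig olefination of the benzylic ylide onto the ketone closes the six-membered pyran ring.

Step 5
Reactants: 8 7-(benzyloxy)-3-[2-(benzyloxy)-3,4-dimethoxyphenyl]-2H-chromene
Product: 10 (3R)-3-(2-hydroxy-3,4-dimethoxyphenyl)chroman-7-ol, via dibenzyl isoflavan 9 (not isolated)
Conditions: [Ir(cod)((S)-tBu-PHOX)]BArF (1 mol %), H2 (50 bar), CH2Cl2, rt; then Pd/C (10 wt %), H2 (1 atm), MeOH/EtOAc, rt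
Reagents that add atoms: none
Why: Ir-catalysed asymmetric hydrogenation of a trisubstituted cyclic styrene (Pfaltz type, established for 3-aryl-2H-chromenes) adds H2 to one face of C3=C4 and sets C3 as R under catalyst control, after which Pd/C hydrogenolysis removes both benzyl ethers to give (R)-isomucronulatol.

Step 6
Reactants: 10 (3R)-3-(2-hydroxy-3,4-dimethoxyphenyl)chroman-7-ol
Product: 11 (3R)-7-hydroxy-3-(2-hydroxy-3,4-dimethoxyphenyl)chromane-6-carbaldehyde
Conditions: MgCl2, Et3N, (CH2O)n, MeCN, 80 °C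
Reagents that add atoms: paraformaldehyde, C=O
Why: Casnati–Skattebøl magnesium-phenoxide-directed ortho-formylation; ring B has no free ortho position, and on ring A the unhindered C6 (para to the ring oxygen) is preferred over C8 (between two oxygens), as with 3-alkoxyphenols.

Step 7
Reactants: 12 4-bromobenzene-1,3-diol
Product: 13 2,4-bis(benzyloxy)-1-bromobenzene
Conditions: BnBr (2.2 equiv), K2CO3, DMF, 60 °C
Reagents that add atoms: benzyl bromide, BrCc1ccccc1
Why: double Williamson ether synthesis.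

Step 8
Reactants: 11 (3R)-7-hydroxy-3-(2-hydroxy-3,4-dimethoxyphenyl)chromane-6-carbaldehyde; 13 2,4-bis(benzyloxy)-1-bromobenzene
Product: 16 (3R)-6-{[2,4-bis(benzyloxy)phenyl](4-methylbenzenesulfonyl)methyl}-3-(2-hydroxy-3,4-dimethoxyphenyl)chroman-7-ol, via aryllithium 14 (not isolated), via benzhydrol 15 (not isolated)
Conditions: 13 (3.3 equiv), n-BuLi (3.3 equiv), THF, −78 °C; add 11, −78 → 0 °C; then 4-MeC6H4SO2H (6 equiv), 0 °C → rt
Reagents that add atoms: 4-methylbenzenesulfinic acid, Cc1ccc(cc1)S(=O)O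
Why: bromine–lithium exchange and 1,2-addition to the aldehyde (two equivalents of 14 are spent on the phenols), then SN1 sulfination, in which the doubly activated benzhydrol ionises under the sulfinic acid and is trapped at sulfur to give the ortho-quinone methide precursor as an inconsequential mixture of epimers at the sulfonyl carbon.

Step 9
Reactants: 17 2-[4-(benzyloxy)phenyl]ethan-1-ol
Product: 18 2-[4-(benzyloxy)phenyl]acetaldehyde
Conditions: DMP, CH2Cl2, 0 °C → rt; used at once
Reagents that add atoms: none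
Why: Dess–Martin oxidation gives the enolisable arylacetaldehyde under neutral conditions without over-oxidation.

Step 10
Reactants: 16 (3R)-6-{[2,4-bis(benzyloxy)phenyl](4-methylbenzenesulfonyl)methyl}-3-(2-hydroxy-3,4-dimethoxyphenyl)chroman-7-ol; 18 2-[4-(benzyloxy)phenyl]acetaldehyde
Product: 20 (1S)-1-[2,4-bis(benzyloxy)phenyl]-3-[4-(benzyloxy)phenyl]-1-[(3R)-7-hydroxy-3-(2-hydroxy-3,4-dimethoxyphenyl)chroman-6-yl]propan-2-one, via o-quinone methide 19 (not isolated)
Conditions: cis-2-(pentafluorophenyl)-5a,10b-dihydro-4H,6H-indeno[2,1-b][1,2,4]triazolo[4,3-d][1,4]oxazin-2-ium tetrafluoroborate (20 mol %, with the enantiomer chosen for 1S in 20), K2CO3 (2.5 equiv), 4 Å MS, CH2Cl2, 0 °C; 18 (2.5 equiv) by syringe pump over 6 h; pH 7 buffer quench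
Reagents that add atoms: none
Why: Proposed new method: K2CO3 deprotonates the C7 phenol and 1,4-elimination of sulfinate gives the (E)-ortho-quinone methide 19, while the triazolylidene turns 18 into its nucleophilic carbene–aldehyde adduct (acyl anion equivalent), whose Stetter-type 1,4-addition to the exocyclic carbon of 19 is driven by rearomatisation, joins two carbons that are both electrophilic in 18 and 19, and sets C1 by attack on the Re face (ring A carbon > ring D carbon > H) under control of the chiral carbene; the ortho phenoxide formed disfavours enolisation of the new α,α-diaryl ketone; the closest known reactions are the thiazolium-catalysed acylation of ortho-quinone methides to α-aryl ketones, carbene-catalysed 1,6-additions of aldehydes to para-quinone methides, and enantioselective carbene-enolate and homoenolate annulations of sulfone-derived ortho-quinone methides.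

Step 11
Reactants: 20 (1S)-1-[2,4-bis(benzyloxy)phenyl]-3-[4-(benzyloxy)phenyl]-1-[(3R)-7-hydroxy-3-(2-hydroxy-3,4-dimethoxyphenyl)chroman-6-yl]propan-2-one
Product: 21 (1S,2R)-1-[2,4-bis(benzyloxy)phenyl]-3-[4-(benzyloxy)phenyl]-1-[(3R)-7-hydroxy-3-(2-hydroxy-3,4-dimethoxyphenyl)chroman-6-yl]propan-2-ol
Conditions: (S)-Me-CBS (0.5 equiv), BH3·SMe2 (3.5 equiv), THF, −20 °C, slow addition of 20; MeOH quench
Reagents that add atoms: none
Why: Corey–Bakshi–Shibata reduction, in which the (S)-oxazaborolidine treats the branched diarylmethyl group as the large substituent and the benzyl group as the small one and so delivers hydride to give the 2R carbinol by reagent control (same sense as acetophenone to (R)-1-phenylethanol), under non-basic conditions that leave C1 untouched.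

Step 12
Reactants: 21 (1S,2R)-1-[2,4-bis(benzyloxy)phenyl]-3-[4-(benzyloxy)phenyl]-1-[(3R)-7-hydroxy-3-(2-hydroxy-3,4-dimethoxyphenyl)chroman-6-yl]propan-2-ol
Product: 22 (1R,2R)-1-(2,4-dihydroxyphenyl)-1-[(3R)-7-hydroxy-3-(2-hydroxy-3,4-dimethoxyphenyl)chroman-6-yl]-3-(4-hydroxyphenyl)propan-2-ol
Conditions: H2 (1 atm), Pd/C (10 wt %), EtOAc/MeOH, rt
Reagents that add atoms: none
Why: hydrogenolysis of the three benzyl aryl ethers, the only benzylic C–O bonds present, leaves the methyl ethers, the homobenzylic alcohol and all three stereocentres unchanged.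

## Compound list

1 | 1-(2-hydroxy-3,4-dimethoxyphenyl)ethan-1-one | CC(=O)c1ccc(OC)c(OC)c1O | starting material
2 | 1-[2-(benzyloxy)-3,4-dimethoxyphenyl]ethan-1-one | CC(=O)c1ccc(OC)c(OC)c1OCc1ccccc1 | intermediate
3 | 1-[2-(benzyloxy)-3,4-dimethoxyphenyl]-2-bromoethan-1-one | O=C(CBr)c1ccc(OC)c(OC)c1OCc1ccccc1 | intermediate
4 | 4-(benzyloxy)-2-hydroxybenzaldehyde | O=Cc1ccc(OCc2ccccc2)cc1O | starting material
5 | 5-(benzyloxy)-2-(hydroxymethyl)phenol | OCc1ccc(OCc2ccccc2)cc1O | intermediate (not isolated)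
6 | [4-(benzyloxy)-2-hydroxybenzyl]triphenylphosphonium bromide | [Br-].Oc1cc(OCc2ccccc2)ccc1C[P+](c1ccccc1)(c1ccccc1)c1ccccc1 | intermediate
7 | {4-(benzyloxy)-2-[2-(2-(benzyloxy)-3,4-dimethoxyphenyl)-2-oxoethoxy]benzyl}triphenylphosphonium bromide | [Br-].COc1ccc(C(=O)COc2cc(OCc3ccccc3)ccc2C[P+](c2ccccc2)(c2ccccc2)c2ccccc2)c(OCc2ccccc2)c1OC | intermediate (not isolated)
8 | 7-(benzyloxy)-3-[2-(benzyloxy)-3,4-dimethoxyphenyl]-2H-chromene | COc1ccc(C2=Cc3ccc(OCc4ccccc4)cc3OC2)c(OCc2ccccc2)c1OC | intermediate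
9 | (3R)-7-(benzyloxy)-3-[2-(benzyloxy)-3,4-dimethoxyphenyl]chromane | COc1ccc([C@@H]2COc3cc(OCc4ccccc4)ccc3C2)c(OCc2ccccc2)c1OC | intermediate (not isolated)
10 | (3R)-3-(2-hydroxy-3,4-dimethoxyphenyl)chroman-7-ol, (R)-isomucronulatol | COc1ccc([C@@H]2COc3cc(O)ccc3C2)c(O)c1OC | intermediate
11 | (3R)-7-hydroxy-3-(2-hydroxy-3,4-dimethoxyphenyl)chromane-6-carbaldehyde | COc1ccc([C@@H]2COc3cc(O)c(C=O)cc3C2)c(O)c1OC | intermediate
12 | 4-bromobenzene-1,3-diol | Oc1ccc(Br)c(O)c1 | starting material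
13 | 2,4-bis(benzyloxy)-1-bromobenzene | Brc1ccc(OCc2ccccc2)cc1OCc1ccccc1 | intermediate
14 | [2,4-bis(benzyloxy)phenyl]lithium | [Li]c1ccc(OCc2ccccc2)cc1OCc1ccccc1 | intermediate (not isolated)
15 | (3R)-6-{[2,4-bis(benzyloxy)phenyl](hydroxy)methyl}-3-(2-hydroxy-3,4-dimethoxyphenyl)chroman-7-ol, both carbinol epimers | COc1ccc([C@@H]2COc3cc(O)c(C(O)c4ccc(OCc5ccccc5)cc4OCc4ccccc4)cc3C2)c(O)c1OC | intermediate (not isolated)
16 | (3R)-6-{[2,4-bis(benzyloxy)phenyl](4-methylbenzenesulfonyl)methyl}-3-(2-hydroxy-3,4-dimethoxyphenyl)chroman-7-ol, both epimers at the sulfonyl carbon | COc1ccc([C@@H]2COc3cc(O)c(C(c4ccc(OCc5ccccc5)cc4OCc4ccccc4)S(=O)(=O)c4ccc(C)cc4)cc3C2)c(O)c1OC | intermediate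
17 | 2-[4-(benzyloxy)phenyl]ethan-1-ol | OCCc1ccc(OCc2ccccc2)cc1 | starting material
18 | 2-[4-(benzyloxy)phenyl]acetaldehyde | O=CCc1ccc(OCc2ccccc2)cc1 | intermediate
19 | (3R,6E)-6-{[2,4-bis(benzyloxy)phenyl]methylidene}-3-(2-hydroxy-3,4-dimethoxyphenyl)-3,4-dihydro-2H-chromen-7(6H)-one | COc1ccc([C@@H]2COC3=CC(=O)/C(=C/c4ccc(OCc5ccccc5)cc4OCc4ccccc4)C=C3C2)c(O)c1OC | intermediate (not isolated)
20 | (1S)-1-[2,4-bis(benzyloxy)phenyl]-3-[4-(benzyloxy)phenyl]-1-[(3R)-7-hydroxy-3-(2-hydroxy-3,4-dimethoxyphenyl)chroman-6-yl]propan-2-one | COc1ccc([C@@H]2COc3cc(O)c([C@@H](c4ccc(OCc5ccccc5)cc4OCc4ccccc4)C(=O)Cc4ccc(OCc5ccccc5)cc4)cc3C2)c(O)c1OC | intermediate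
21 | (1S,2R)-1-[2,4-bis(benzyloxy)phenyl]-3-[4-(benzyloxy)phenyl]-1-[(3R)-7-hydroxy-3-(2-hydroxy-3,4-dimethoxyphenyl)chroman-6-yl]propan-2-ol | COc1ccc([C@@H]2COc3cc(O)c([C@@H](c4ccc(OCc5ccccc5)cc4OCc4ccccc4)[C@H](O)Cc4ccc(OCc5ccccc5)cc4)cc3C2)c(O)c1OC | intermediate
22 | (1R,2R)-1-(2,4-dihydroxyphenyl)-1-[(3R)-7-hydroxy-3-(2-hydroxy-3,4-dimethoxyphenyl)chroman-6-yl]-3-(4-hydroxyphenyl)propan-2-ol | COc1ccc([C@@H]2COc3cc(O)c([C@@H](c4ccc(O)cc4O)[C@H](O)Cc4ccc(O)cc4)cc3C2)c(O)c1OC | target

## Step count and weak points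

Total step count: 12. Longest linear sequence: 9 steps (1 → 2 → 3 → 8 → 10 → 11 → 16 → 20 → 21 → 22, steps 1, 2, 4, 5, 6, 8, 10, 11, 12).

The three steps most likely to fail:

**Step 10.** The arylacetaldehyde 18 can be lost to aldol condensation, the carbene–aldehyde adduct can reduce 19 by hydride transfer instead of adding to it, the facial selectivity is untested, and C1 of 20 may epimerise if the base is too strong. The fallback sets out from 18 and 16 and comes back at 20. Aldehyde 18 is converted with propane-1,3-dithiol and BF3·OEt2 in CH2Cl2 into 2-[4-(benzyloxy)benzyl]-1,3-dithiane F1. n-BuLi in THF at −30 °C turns this into {2-[4-(benzyloxy)benzyl]-1,3-dithian-2-yl}lithium F2. Adding 3.3 equivalents of it to sulfone 16 at −78 → 0 °C deprotonates both phenols, releases 19 and adds 1,4, giving (3R)-6-{[2,4-bis(benzyloxy)phenyl]{2-[4-(benzyloxy)benzyl]-1,3-dithian-2-yl}methyl}-3-(2-hydroxy-3,4-dimethoxyphenyl)chroman-7-ol F3 as both C1 epimers. MeI and CaCO3 in aqueous MeCN unmask 20 together with its C1 epimer (1R)-1-[2,4-bis(benzyloxy)phenyl]-3-[4-(benzyloxy)phenyl]-1-[(3R)-7-hydroxy-3-(2-hydroxy-3,4-dimethoxyphenyl)chroman-6-yl]propan-2-one F4. The two are separated by preparative HPLC and the unwanted one is recycled by equilibration with DBU in THF.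

**Step 11.** The free ortho phenol can close onto the ketone and dehydrate to a benzofuran under Lewis acid, the aryloxyborane formed from the phenol may deliver hydride without catalyst control, and the oxazaborolidine has to tell a diarylmethyl from a benzyl group. The fallback avoids the ketone altogether; it sets out from 17 and 16 and comes back at 21. Alcohol 17 is acylated with N,N-diisopropylcarbamoyl chloride and NaH in THF to 2-[4-(benzyloxy)phenyl]ethyl N,N-diisopropylcarbamate F5. s-BuLi and (−)-sparteine in Et2O at −78 °C remove the pro-S proton to give [(1S)-2-[4-(benzyloxy)phenyl]-1-{[di(propan-2-yl)carbamoyl]oxy}ethyl]lithium F6. This configurationally stable α-oxygenated carbanion adds with retention to 19, liberated from 16 with LiN(SiMe3)2 (2.1 equiv) at −78 → −40 °C, and gives (1S,2R)-1-[2,4-bis(benzyloxy)phenyl]-3-[4-(benzyloxy)phenyl]-1-[(3R)-7-hydroxy-3-(2-hydroxy-3,4-dimethoxyphenyl)chroman-6-yl]propan-2-yl N,N-diisopropylcarbamate F7. The C2 configuration is fixed by the sparteine-controlled lithiation; the C1 epimer, if formed, is removed by chromatography. LiAlH4 in refluxing THF cleaves the carbamate to 21.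

**Step 5.** The ortho-benzyloxy group on the 3-aryl ring may slow the Ir hydrogenation or erode its selectivity. The fallback sets out from 8 and comes back at 10. Hydrogenation of 8 over Pd/C (H2, 1 atm, EtOAc/MeOH) reduces the alkene and removes both benzyl groups to give racemic 3-(2-hydroxy-3,4-dimethoxyphenyl)chroman-7-ol F8. Preparative chiral SFC on an amylose tris(3,5-dimethylphenylcarbamate) phase then delivers 10, and (3S)-3-(2-hydroxy-3,4-dimethoxyphenyl)chroman-7-ol F9 is discarded.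

## Further compounds

F1 | step 10 | 2-[4-(benzyloxy)benzyl]-1,3-dithiane | C1CSC(Cc2ccc(OCc3ccccc3)cc2)SC1
F2 | step 10 | {2-[4-(benzyloxy)benzyl]-1,3-dithian-2-yl}lithium | [Li]C1(Cc2ccc(OCc3ccccc3)cc2)SCCCS1
F3 | step 10 | (3R)-6-{[2,4-bis(benzyloxy)phenyl]{2-[4-(benzyloxy)benzyl]-1,3-dithian-2-yl}methyl}-3-(2-hydroxy-3,4-dimethoxyphenyl)chroman-7-ol, both C1 epimers | COc1ccc([C@@H]2COc3cc(O)c(C(c4ccc(OCc5ccccc5)cc4OCc4ccccc4)C4(Cc5ccc(OCc6ccccc6)cc5)SCCCS4)cc3C2)c(O)c1OC
F4 | step 10 | (1R)-1-[2,4-bis(benzyloxy)phenyl]-3-[4-(benzyloxy)phenyl]-1-[(3R)-7-hydroxy-3-(2-hydroxy-3,4-dimethoxyphenyl)chroman-6-yl]propan-2-one | COc1ccc([C@@H]2COc3cc(O)c([C@H](c4ccc(OCc5ccccc5)cc4OCc4ccccc4)C(=O)Cc4ccc(OCc5ccccc5)cc4)cc3C2)c(O)c1OC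
F5 | step 11 | 2-[4-(benzyloxy)phenyl]ethyl N,N-diisopropylcarbamate | CC(C)N(C(C)C)C(=O)OCCc1ccc(OCc2ccccc2)cc1
F6 | step 11 | [(1S)-2-[4-(benzyloxy)phenyl]-1-{[di(propan-2-yl)carbamoyl]oxy}ethyl]lithium | [Li][C@H](OC(=O)N(C(C)C)C(C)C)Cc1ccc(OCc2ccccc2)cc1
F7 | step 11 | (1S,2R)-1-[2,4-bis(benzyloxy)phenyl]-3-[4-(benzyloxy)phenyl]-1-[(3R)-7-hydroxy-3-(2-hydroxy-3,4-dimethoxyphenyl)chroman-6-yl]propan-2-yl N,N-diisopropylcarbamate | COc1ccc([C@@H]2COc3cc(O)c([C@@H](c4ccc(OCc5ccccc5)cc4OCc4ccccc4)[C@H](OC(=O)N(C(C)C)C(C)C)Cc4ccc(OCc5ccccc5)cc4)cc3C2)c(O)c1OC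
F8 | step 5 | racemic 3-(2-hydroxy-3,4-dimethoxyphenyl)chroman-7-ol | COc1ccc(C2COc3cc(O)ccc3C2)c(O)c1OC
F9 | step 5 | (3S)-3-(2-hydroxy-3,4-dimethoxyphenyl)chroman-7-ol | COc1ccc([C@H]2COc3cc(O)ccc3C2)c(O)c1OC
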